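# Target: proposed total synthesis by two allylic transpositions

## The problem

1. Atoms are numbered in the order of the SMILES (C1–C30).
   - Ring A is C2–C3–C4=C5–C6–C28 and ring B is C5–C6–C7–C8–C9–C10.
   - The bridge is C12–C13.
   - Ring C is C14–C16–C23–C24–C25–C26 and ring D is C16=C17–C18–C19–C20–C23.
   - The methyl groups are C1 (on C2), C11 (C10), C15 (C14), C21/C22 (C20), C27 (C26) and C29 (C28). C30 is the benzylic CH2.
2. Two different octalins are tied by a CH2CH2 bridge whose ends, C10 and C14, are both quaternary stereocentres. Every bond of the string C10–C12–C13–C14 is therefore neopentylic, nothing between the halves can relay stereochemical information, and each half needs its own source of absolute configuration.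
3. There are seven stereocentres (2R, 6S, 10S, 28R; 14R, 23R, 26S). On A/B, H6, C12, C30 and C1 lie on one face (called β) and C11 and C29 on the other, so the vicinal methyls C1/C29 are trans. On C/D only C13 is β, while H23, C15 and C27 are α.
4. C28 is a second quaternary centre, benzyl-bearing and wedged between C2 and C6, so these three must be set in relation to each other. C23 is the only centre that can be corrected by equilibration (next to a C16 carbonyl). C10 and C14 have no neighbour that would bias them reliably.
5. The trisubstituted alkenes C4=C5 and C16=C17 lie one proton shift from the tetrasubstituted isomers C5=C6 and C16=C23, so strong acid is excluded once they exist. The hydroquinone is air-sensitive and the aryl sulfates are labile to acid and heat, so they come last.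
6. The feature that opens the problem is that both quaternary carbons are allylic termini of the ring-fusion alkenes: C4=C5–C10(–C12) in rings A/B and C17=C16–C14(–C13) in rings D/C.
7. Moving each double bond one place (C5=C10, C16=C14) and placing oxygen at C4 or C17 gives 2-alkylidenecyclohexanols. From these, C10–C12 and C14–C13 can be made by allylic transposition with 1,3-chirality transfer. That one event creates the quaternary centre, puts the alkene where the target has it and, at C14, joins the halves.

## Retrosynthesis

**37 ⇒ 33.** The two O–S bonds are cut first, and behind them hydroquinone 35 is masked. Compound 33 carries the arene as its 2,5-dimethyl ether, which survives organometallics, base, hydride and 140 °C. The forward steps are oxidative demethylation to quinone 34, reduction to 35 and sulfation through salt 36. None of them needs strong acid, and none touches a stereocentre.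

**33 ⇒ 20 + 29 (key cut).** C13–C14 is cut, the alkene is moved back to C16=C14 and an ester oxygen is placed at C17.
- A cut at C12–C13 would create no stereocentre and would leave two finished quaternary centres to be made separately.
- The cut at C10–C12 is kept for the reaction that brings in the bridge carbons.
- The precursors are a primary iodide (20, C24) and an allylic picolinate (29, C14 core) that has no quaternary stereocentre.
- The forward reaction must be γ-selective and anti. Since C13 has to arrive β, the C17–O bond must be α, which is the axial position on ring D.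

**20 ⇒ 16 (via 18, 19).** C10–C12 is cut in the same way, giving C5=C10 and oxygen at C4.
- Here the new bond must lie on the same face as the axial C4β-hydroxyl, so the suprafacial [3,3] shift is the fitting transposition.
- Its Eschenmoser variant delivers exactly C12 and C13 (amide 18). Reduction (19) and iodination give 20.
- The same retron thus serves twice, syn on the left and anti on the right, each time from the axial alcohol, which is the epimer that is easy to make.

**16 ⇒ 15 ⇒ 13.** The C4–H bond (hydride) and then C5=C10 (aldol condensation) are cut. The bicyclic enone 15 falls back to monocyclic ketone 13 with a masked 4-oxopentyl chain. Only C5 can close a fused six-membered ring and lose water, so the forward reaction needs no regiocontrol beyond reversibility.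

**13 ⇒ 12 ⇒ 8.** C2–C1 and C6–C7 are cut. Both carbons are β to the same C4 carbonyl, so ring A is the double conjugate adduct of the achiral dienone 8.
- The stereotriad C2/C28/C6 shrinks to one prochiral quaternary carbon.
- The first addition must choose one of two enantiotopic alkenes and the face anti to the benzyl group. This sets C6 and C28 together.
- The second addition must come trans to the new chain, which sets C2.
- Adding the chain first and the methyl second is what gives the C1/C29-trans relation.

**8 ⇒ 6 ⇒ 3 + 4; 3 ⇒ 1 + 2.** Dehydrogenation, Robinson annulation and a Heck reaction take 8 back to iodoarene 1, methallyl alcohol 2 and methyl vinyl ketone 4. No stereochemistry is involved.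

**29 ⇒ 28 ⇒ 27.** After the ester, C16–C17 is cut. Ring D is closed while C14 is still sp2, so the closure does not have to fight a neighbouring quaternary centre. Compound 27 is monocyclic. The forward reaction must couple an alkenyl triflate with an aldehyde and place the oxygen axial.

**27 ⇒ 26 ⇒ 25 ⇒ 24 ⇒ 21 + 22.** C14–C15 (methylation) and C19–C20 (conjugate addition) are cut.
- What remains is (S)-pulegone 21. Its ten carbons map onto C14, C16, C23–C26, C27 and the C20(C21)(C22) unit.
- Its stereocentre is C26, its carbonyl carbon is C16 and its isopropylidene carbon is C20.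
- C23 follows from C26 by equilibration (trans, both groups equatorial).
- Bromoacetal 22 brings C17–C19.

## Roads not taken

**Alternative 1:** the most obvious cut, C12–C13 in the middle of the bridge. The forward key step would be a Julia–Kocienski olefination of neopentyl aldehyde A1 with neopentyl sulfone A2 to give alkene A3, followed by saturation of C12=C13.
- Both reacting carbons sit next to a quaternary centre, so addition and elimination are slow.
- The new alkene lies between two quaternary carbons, so it has no steric advantage over C4=C5 and C16=C17 in a reduction.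
- The coupling makes no stereocentre. Both quaternary centres and both alkene positions would still have to be solved inside A1 and A2, each with its own one-carbon unit and redox adjustment.
- The chosen plan makes C14 in the coupling itself and needs no later reduction.

**Alternative 2:** the biomimetic road. C15 is moved back from C14 to C16 and C29 from C28 to C6, which leads to the unrearranged trans,trans-bis(decalin) diene A4. The forward key step would be Lewis-acid protonation of both exocyclic methylenes, followed by two cascades of 1,2-hydride and 1,2-methyl shifts. These would end by loss of H17 on the right and, after one more hydride shift, by loss of H4 on the left.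
- Each shift is suprafacial and anti to the one before. C15 would therefore end on the face opposite to H23, and C1 on the same face as C29. The given structure has the reverse relation in both halves.
- Two different terminations would be required in one flask, both against the tetrasubstituted alkenes that the same acid favours.
- A4 still contains the C10 quaternary centre and the hindered bridge.

**Alternative 3:** cut C10–C12 and C13–C14 at once. The forward key step would be a double Ireland–Claisen rearrangement of the mixed succinate A5 (esters at C4β–O and C17β–O) to diacid A6, followed by double decarboxylation.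
- It is the most convergent reading of the retron, but it is suprafacial on both sides. On rings C/D it therefore needs the C17β ester, which is equatorial, strained against C15 and can react only through a boat-like ring D.
- The second shift would have to build a quaternary–tertiary–tertiary–quaternary string.
- The two extra carboxyl groups would have to leave through radicals at C12 and C13. These are 2,2-disubstituted but-3-enyl radicals and are prone to 1,2-vinyl migration.
- The chosen plan leaves no atom to remove and lets each half use the syn or anti course that fits its axial alcohol.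

Key step: step 17

Assumption: the SMILES is read as the free bis(hydrogen sulfate). Because this strong acid endangers the two alkenes, the compound is kept as salt 36, and the acid form is released only at the very end by cold cation exchange.

## Route

Step 1
Reactants: 1 2-iodo-1,4-dimethoxybenzene; 2 2-methylprop-2-en-1-ol
Product: 3 3-(2,5-dimethoxyphenyl)-2-methylpropanal (racemic)
Conditions: Pd(OAc)2 (2 mol %), n-Bu4NCl, NaHCO3, DMF, 60 °C
Reagents that add atoms: none
Why: Heck arylation of an allylic alcohol; insertion at the CH2 terminus, β-hydride elimination toward the carbinol and tautomerisation give the saturated aldehyde directly. The stereocentre does not matter because it becomes prochiral in 8.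

Step 2
Reactants: 3 3-(2,5-dimethoxyphenyl)-2-methylpropanal; 4 but-3-en-2-one
Product: 6 4-(2,5-dimethoxybenzyl)-4-methylcyclohex-2-en-1-one (racemic), via pyrrolidine enamine 5 (not isolated)
Conditions: pyrrolidine, toluene, reflux (−H2O); 4, 0 °C → rt; AcOH, NaOAc, H2O, reflux
Reagents that add atoms: none
Why: Stork enamine Michael addition followed by hydrolysis and aldol condensation (Robinson annulation of an α-branched aldehyde) is the standard entry to 4,4-disubstituted cyclohexenones. The enamine conditions avoid acid-induced closure of the electron-rich arene onto the aldehyde.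

Step 3
Reactants: 6 4-(2,5-dimethoxybenzyl)-4-methylcyclohex-2-en-1-one
Product: 8 4-(2,5-dimethoxybenzyl)-4-methylcyclohexa-2,5-dien-1-one (achiral), via silyl dienol ether 7 (not isolated)
Conditions: LDA, THF, −78 °C; TMSCl; then Pd(OAc)2 (1.05 equiv), MeCN, rt
Reagents that add atoms: none
Why: Kinetic α′-deprotonation gives the cross-conjugated silyl dienol ether, and Saegusa–Ito oxidation gives the dienone; the quaternary carbon blocks aromatisation. Pd(II) is preferred to a quinone oxidant, which could attack the dimethoxybenzyl CH2.

Step 4
Reactants: 8 4-(2,5-dimethoxybenzyl)-4-methylcyclohexa-2,5-dien-1-one; 9 2-(3-chloropropyl)-2-methyl-1,3-dioxolane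
Product: 12 4-(2,5-dimethoxybenzyl)-4-methyl-5-[3-(2-methyl-1,3-dioxolan-2-yl)propyl]cyclohex-2-en-1-one (C7 chain α and H6 β; at C28 benzyl β and methyl α), via Grignard reagent 10 (not isolated), via diorganozinc 11 (not isolated)
Conditions: 9, Mg, THF; ZnCl2 (0.5 equiv), 1,4-dioxane, filtration; Cu(OTf)2 (2 mol %), (S,R,R)-BINOL bis(1-phenylethyl)amine phosphoramidite (4 mol %), toluene, −30 °C; 8; aq. work-up
Reagents that add atoms: none
Why: Cu/phosphoramidite-catalysed enantioselective conjugate addition of a functionalised dialkylzinc, a reaction type known for acetal-bearing zinc reagents and for desymmetrising 4,4-disubstituted cyclohexadienones. The catalyst accepts one prochiral face of a β-carbon and the substrate directs attack anti to the benzyl group; only attack at C6 from the α face meets both demands, so C6 and C28 are set together. The ligand antipode is chosen by analogy with the sense known for simple cyclohexenones.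

Step 5
Reactants: 12 enone from step 4
Product: 13 4-(2,5-dimethoxybenzyl)-3,4-dimethyl-5-[3-(2-methyl-1,3-dioxolan-2-yl)propyl]cyclohexan-1-one (C1 β; C29 α; C30 β; C7 α)
Conditions: Me2CuLi (2 equiv), Et2O, −40 → 0 °C; aq. work-up
Reagents that add atoms: lithium dimethylcuprate, [Li+].C[Cu-]C
Why: Gilman conjugate addition. In the reactive half-chair the C7 chain is equatorial and C29 is pseudoaxial on the α face, so axial attack at C2 comes from the β face, trans to the chain (the usual 3,5-trans outcome for 5-substituted cyclohexenones). The other conformer would force the reagent into a 1,3-diaxial clash with the chain.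

Step 6
Reactants: 13 ketal ketone from step 5
Product: 15 4-(2,5-dimethoxybenzyl)-3,4,8-trimethyl-3,4,4a,5,6,7-hexahydronaphthalen-1(2H)-one (rings A/B; C4=O; C5=C10; H6 β), via diketone 14 (not isolated)
Conditions: HCl (cat.), THF–H2O, rt; solvent change; KOH, MeOH, reflux
Reagents that add atoms: none
Why: Ketal hydrolysis followed by intramolecular aldol condensation. Only attack of C5 on the C10 ketone closes a fused six-membered ring and can dehydrate, whereas the bridged ketol from C9 attacking C4 cannot lose water and reverts. C2, C6 and C28 are not enolisable.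

Step 7
Reactants: 15 enone from step 6
Product: 16 4-(2,5-dimethoxybenzyl)-3,4,8-trimethyl-1,2,3,4,4a,5,6,7-octahydronaphthalen-1-ol (C4–OH β and axial; cis to H6 and to C1)
Conditions: L-Selectride, THF, −78 °C; then NaOH, H2O2
Reagents that add atoms: none
Why: 1,2-Reduction of a β,β-disubstituted enone by a bulky hydride. The axial C1 methyl blocks the β face, so hydride comes from the α (equatorial) side and the alcohol ends axial, as with 3-axially substituted cyclohexanones. An equatorial C–O bond would also meet A(1,3) strain with C11.

Step 8
Reactants: 16 allylic alcohol from step 7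
Product: 18 2-[5-(2,5-dimethoxybenzyl)-1,5,6-trimethyl-1,2,3,4,4a,5,6,7-octahydronaphthalen-1-yl]-N,N-dimethylacetamide (C12 β and C11 α at C10; C4=C5), via ketene N,O-acetal 17 (not isolated)
Conditions: MeC(OMe)2NMe2 (5 equiv), xylene, 140 °C, MeOH distilled off
Reagents that add atoms: N,N-dimethylacetamide dimethyl acetal, CC(OC)(OC)N(C)C
Why: Eschenmoser–Claisen rearrangement under neutral conditions. The axial C4β–O bond is parallel to the C5=C10 π system, and the suprafacial [3,3] shift delivers C12 to the β face of C10, which is also the axial, chair-forming direction on ring B. C10 is thus set by C4, the alkene lands at C4=C5, and both bridge carbons are introduced.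

Step 9
Reactants: 18 amide from step 8
Product: 19 2-[5-(2,5-dimethoxybenzyl)-1,5,6-trimethyl-1,2,3,4,4a,5,6,7-octahydronaphthalen-1-yl]ethan-1-ol
Conditions: LiEt3BH (3 equiv), THF, 0 °C → rt; aq. work-up
Reagents that add atoms: none
Why: Reduction of a tertiary amide to the primary alcohol with lithium triethylborohydride is a known transformation. Alkene, aryl ethers and all stereocentres are untouched.

Step 10
Reactants: 19 alcohol from step 9
Product: 20 5-(2,5-dimethoxybenzyl)-1-(2-iodoethyl)-1,5,6-trimethyl-1,2,3,4,4a,5,6,7-octahydronaphthalene
Conditions: I2, PPh3, imidazole, CH2Cl2, 0 °C → rt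
Reagents that add atoms: iodine, II
Why: Appel-type iodination of a primary alcohol. C13 is one carbon removed from the quaternary centre, so SN2 displacement is unhindered.

Step 11
Reactants: 21 (S)-(−)-pulegone; 22 2-(2-bromoethyl)-1,3-dioxolane
Product: 24 (2R,5S)-2-[4-(1,3-dioxolan-2-yl)-2-methylbutan-2-yl]-5-methylcyclohexan-1-one (2,5-trans; H23 α; C27 α), via Grignard reagent 23 (not isolated)
Conditions: 22, Mg, THF, ≤30 °C; CuBr·SMe2 (20 mol %), THF–Me2S, −78 °C; 21, −78 → 0 °C; aq. work-up; then KOH (cat.), EtOH, reflux
Reagents that add atoms: none
Why: Copper-catalysed conjugate addition of a Grignard reagent to the s-cis enone of pulegone is the established route to 8-substituted menthones, and it makes the C20 gem-dimethyl carbon. Base equilibration at C23 favours the diequatorial trans isomer, so C23 is set by C26 from the chiral pool.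

Step 12
Reactants: 24 ketone from step 11
Product: 25 6-[4-(1,3-dioxolan-2-yl)-2-methylbutan-2-yl]-2,3-dimethylcyclohexan-1-one (C14 epimers; C23 and C26 as in 24)
Conditions: LDA, THF, −78 °C; MeI, −78 → −20 °C
Reagents that add atoms: iodomethane, CI
Why: Kinetic enolate alkylation. Deprotonation occurs at the C14 methylene because C23–H is shielded by the adjacent quaternary C20. The new centre is erased in the next step.

Step 13
Reactants: 25 ketone from step 12
Product: 26 6-[4-(1,3-dioxolan-2-yl)-2-methylbutan-2-yl]-2,3-dimethylcyclohex-1-en-1-yl trifluoromethanesulfonate (C16=C14; H23 α; C27 α)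
Conditions: KHMDS, THF, −78 → 0 °C; PhNTf2, −78 °C → rt
Reagents that add atoms: N-phenylbis(trifluoromethanesulfonimide), O=S(=O)(N(c1ccccc1)S(=O)(=O)C(F)(F)F)C(F)(F)F
Why: Enol triflate formation. Both accessibility and enolate stability favour the C14 side over C23, where the tert-alkyl group would be forced into the enolate plane. C23 and C26 are untouched.

Step 14
Reactants: 26 enol triflate from step 13
Product: 27 4-methyl-4-[3,4-dimethyl-2-(trifluoromethylsulfonyloxy)cyclohex-2-en-1-yl]pentanal (H23 α; C27 α)
Conditions: HCl (cat.), THF–H2O, rt
Reagents that add atoms: water, O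
Why: Acetal hydrolysis. The electron-poor alkenyl triflate resists dilute acid and is too deactivated for a Prins-type reaction with the freed aldehyde.

Step 15
Reactants: 27 triflate aldehyde from step 14
Product: 28 4,4,7,8-tetramethyl-1,2,3,4,4a,5,6,7-octahydronaphthalen-1-ol (rings D/C; C17–OH α and axial; cis to H23; C27 α)
Conditions: CrCl2 (6 equiv), NiCl2 (2 mol %), DMF, rt, 5 mM; aq. work-up
Reagents that add atoms: none
Why: Intramolecular Nozaki–Hiyama–Kishi reaction of an alkenyl triflate with an aldehyde closes six-membered ring D at C16–C17 while C14 is still sp2. In the chair-like closure the C17 oxygen should take the axial α position, because an equatorial C–O bond would meet A(1,3) strain with the cis methyl C15.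

Step 16
Reactants: 28 allylic alcohol from step 15
Product: 29 4,4,7,8-tetramethyl-1,2,3,4,4a,5,6,7-octahydronaphthalen-1-yl pyridine-2-carboxylate (C17–O α)
Conditions: picolinic acid, DCC, DMAP (cat.), CH2Cl2, rt
Reagents that add atoms: picolinic acid, O=C(O)c1ccccn1
Why: Steglich esterification proceeds with retention at C17 and installs the chelating leaving group needed for step 17.

Step 17
Reactants: 20 iodide from step 10; 29 picolinate from step 16
Product: 33 hydroquinone dimethyl ether (complete C38 skeleton; C13 β and C15 α at C14; C16=C17), via organolithium 30 (not isolated), via Grignard reagent 31 (not isolated), via organocopper reagent 32 (not isolated)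
Conditions: 20 (1.3 equiv), t-BuLi (2.6 equiv), Et2O–pentane, −78 °C; MgBr2·OEt2, −78 → 0 °C; CuBr·SMe2 (1.3 equiv), THF, −30 °C; 29 (1.0 equiv), −30 → 0 °C; aq. work-up
Reagents that add atoms: none
Why: MgBr2 is chelated by the pyridine N and the carbonyl O of the picolinate, which makes the axial C17α–O bond a very good leaving group; the alkylcopper binds C16=C14 on the β face, where its filled d orbital overlaps with π* and the antiperiplanar σ*(C17–O), oxidative addition gives a γ-σ-allylcopper(III) at C14, and fast reductive elimination forms C13–C14. The closest known reaction type is the anti-SN2′ allylic substitution of secondary allylic picolinates with Grignard-derived alkylcopper reagents, which is established for building quaternary carbons with 1,3-chirality transfer. No ring is closed; the step joins the C24 and C14 fragments into the full skeleton. The only new stereocentre, C14, is controlled by the C17 carbinol centre (leaving group α, new bond β), and the α methyl C27 on the neighbouring C26 points away from the incoming copper and reinforces this. The selectivity needed is γ over α attack and substitution over elimination: A(1,3) strain with C15 holds the C–O bond axial and parallel to the π system, direct displacement at C17 is flanked by the tetrasubstituted alkene, the nucleophile is an unhindered primary alkyl, and the electron-poor leaving group speeds reductive elimination before the allylcopper can equilibrate. Because no proton moves, the alkene must appear at C16=C17 and cannot appear at C16=C23. The aryl ethers and C4=C5 are inert to the reagent, and the pent-4-enyl-type organolithium 30 has no favourable cyclisation mode. The price is a boat-like puckering of ring C during β attack, which should be tolerable in an early, leaving-group-driven transition state.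

Step 18
Reactants: 33 dimethyl ether from step 17
Product: 34 quinone (2-substituted 1,4-benzoquinone; terpenoid part unchanged)
Conditions: (NH4)2Ce(NO3)6 (2.5 equiv), MeCN–H2O, 0 °C, 15 min
Reagents that add atoms: water, O
Why: Oxidative demethylation of a 1,4-dimethoxyarene with cerium(IV) is routinely used next to trisubstituted alkenes in terpenoid quinone work. Short contact at 0 °C limits exposure to the nitric acid formed.

Step 19
Reactants: 34 quinone from step 18
Product: 35 hydroquinone
Conditions: Na2S2O4, THF–H2O, rt, argon
Reagents that add atoms: none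
Why: Dithionite reduction of a benzoquinone is neutral, fast and does not affect the alkenes.

Step 20
Reactants: 35 hydroquinone from step 19
Product: 37 target, via bis(pyridinium) disulfate 36 (not isolated)
Conditions: SO3·pyridine (6 equiv), pyridine, rt, argon; then Dowex 50W (H+ form), MeOH–H2O, 0 °C
Reagents that add atoms: sulfur trioxide–pyridine complex, [O-]S(=O)(=O)[n+]1ccccc1
Why: O-Sulfation of phenols with SO3·pyridine in basic medium protects the alkenes; excess reagent drives the hindered ortho oxygen to react. Cold cation exchange releases the acid form.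

## Compound list

1 | 2-iodo-1,4-dimethoxybenzene | COc1ccc(OC)c(I)c1 | starting material
2 | 2-methylprop-2-en-1-ol | C=C(C)CO | starting material
3 | 3-(2,5-dimethoxyphenyl)-2-methylpropanal (racemic) | COc1ccc(OC)c(CC(C)C=O)c1 | intermediate
4 | but-3-en-2-one | C=CC(C)=O | starting material
5 | 1-[3-(2,5-dimethoxyphenyl)-2-methylprop-1-enyl]pyrrolidine | COc1ccc(OC)c(CC(C)=CN2CCCC2)c1 | intermediate
6 | 4-(2,5-dimethoxybenzyl)-4-methylcyclohex-2-en-1-one (racemic) | COc1ccc(OC)c(CC2(C)C=CC(=O)CC2)c1 | intermediate
7 | [4-(2,5-dimethoxybenzyl)-4-methylcyclohexa-1,5-dien-1-yl]oxytrimethylsilane | COc1ccc(OC)c(CC2(C)C=CC(O[Si](C)(C)C)=CC2)c1 | intermediate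
8 | 4-(2,5-dimethoxybenzyl)-4-methylcyclohexa-2,5-dien-1-one | COc1ccc(OC)c(CC2(C)C=CC(=O)C=C2)c1 | intermediate
9 | 2-(3-chloropropyl)-2-methyl-1,3-dioxolane | CC1(CCCCl)OCCO1 | starting material
10 | 3-(2-methyl-1,3-dioxolan-2-yl)propylmagnesium chloride | CC1(CCC[Mg]Cl)OCCO1 | intermediate
11 | bis[3-(2-methyl-1,3-dioxolan-2-yl)propyl]zinc | CC1(CCC[Zn]CCCC2(C)OCCO2)OCCO1 | intermediate
12 | ring A enone, C7 chain α, benzyl β | C1=CC(=O)C[C@@H](CCCC2(C)OCCO2)[C@]1(C)Cc1cc(OC)ccc1OC | intermediate
13 | ring A ketone, C1 β, C29 α, C30 β, C7 α | C[C@@H]1CC(=O)C[C@@H](CCCC2(C)OCCO2)[C@]1(C)Cc1cc(OC)ccc1OC | intermediate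
14 | ring A diketone (4-oxopentyl chain) | C[C@@H]1CC(=O)C[C@@H](CCCC(C)=O)[C@]1(C)Cc1cc(OC)ccc1OC | intermediate
15 | ring A/B enone (C4=O, C5=C10) | C[C@@H]1CC(=O)C2=C(C)CCC[C@H]2[C@]1(C)Cc1cc(OC)ccc1OC | intermediate
16 | ring A/B allylic alcohol, C4–OH β | C[C@@H]1C[C@H](O)C2=C(C)CCC[C@H]2[C@]1(C)Cc1cc(OC)ccc1OC | intermediate
17 | ketene N,O-acetal of 16 | C[C@@H]1C[C@H](OC(=C)N(C)C)C2=C(C)CCC[C@H]2[C@]1(C)Cc1cc(OC)ccc1OC | intermediate
18 | ring A/B dimethylacetamide (C10 quaternary, C4=C5) | C[C@@H]1CC=C2[C@@H](CCC[C@@]2(C)CC(=O)N(C)C)[C@]1(C)Cc1cc(OC)ccc1OC | intermediate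
19 | ring A/B primary alcohol (C13–OH) | C[C@@H]1CC=C2[C@@H](CCC[C@@]2(C)CCO)[C@]1(C)Cc1cc(OC)ccc1OC | intermediate
20 | ring A/B primary iodide (C13–I) | C[C@@H]1CC=C2[C@@H](CCC[C@@]2(C)CCI)[C@]1(C)Cc1cc(OC)ccc1OC | intermediate
21 | (S)-(−)-pulegone | C[C@H]1CCC(=C(C)C)C(=O)C1 | starting material
22 | 2-(2-bromoethyl)-1,3-dioxolane | BrCCC1OCCO1 | starting material
23 | 2-(1,3-dioxolan-2-yl)ethylmagnesium bromide | Br[Mg]CCC1OCCO1 | intermediate
24 | (2R,5S)-2-[4-(1,3-dioxolan-2-yl)-2-methylbutan-2-yl]-5-methylcyclohexan-1-one | C[C@H]1CC[C@H](C(C)(C)CCC2OCCO2)C(=O)C1 | intermediate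
25 | C14-methylated ketone (C14 epimers) | C[C@H]1CC[C@H](C(C)(C)CCC2OCCO2)C(=O)C1C | intermediate
26 | enol triflate (C16=C14) with dioxolane chain | C[C@H]1CC[C@H](C(C)(C)CCC2OCCO2)C(OS(=O)(=O)C(F)(F)F)=C1C | intermediate
27 | enol triflate aldehyde | C[C@H]1CC[C@H](C(C)(C)CCC=O)C(OS(=O)(=O)C(F)(F)F)=C1C | intermediate
28 | ring C/D allylic alcohol, C17–OH α | CC1=C2[C@H](O)CCC(C)(C)[C@H]2CC[C@@H]1C | intermediate
29 | ring C/D allylic picolinate, C17–O α | CC1=C2[C@H](OC(=O)c3ccccn3)CCC(C)(C)[C@H]2CC[C@@H]1C | intermediate
30 | ring A/B alkyllithium (C13–Li) | C[C@@H]1CC=C2[C@@H](CCC[C@@]2(C)CC[Li])[C@]1(C)Cc1cc(OC)ccc1OC | intermediate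
31 | ring A/B alkylmagnesium bromide | C[C@@H]1CC=C2[C@@H](CCC[C@@]2(C)CC[Mg]Br)[C@]1(C)Cc1cc(OC)ccc1OC | intermediate
32 | ring A/B alkylcopper | C[C@@H]1CC=C2[C@@H](CCC[C@@]2(C)CC[Cu])[C@]1(C)Cc1cc(OC)ccc1OC | intermediate
33 | hydroquinone dimethyl ether | C[C@@H]1CC=C2[C@@H](CCC[C@@]2(C)CC[C@@]2(C)C3=CCCC(C)(C)[C@H]3CC[C@@H]2C)[C@]1(C)Cc1cc(OC)ccc1OC | intermediate
34 | quinone | C[C@@H]1CC=C2[C@@H](CCC[C@@]2(C)CC[C@@]2(C)C3=CCCC(C)(C)[C@H]3CC[C@@H]2C)[C@]1(C)CC1=CC(=O)C=CC1=O | intermediate
35 | hydroquinone | C[C@@H]1CC=C2[C@@H](CCC[C@@]2(C)CC[C@@]2(C)C3=CCCC(C)(C)[C@H]3CC[C@@H]2C)[C@]1(C)Cc1cc(O)ccc1O | intermediate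
36 | bis(pyridinium) salt of the target | C[C@@H]1CC=C2[C@@H](CCC[C@@]2(C)CC[C@@]2(C)C3=CCCC(C)(C)[C@H]3CC[C@@H]2C)[C@]1(C)Cc1cc(OS(=O)(=O)[O-])ccc1OS(=O)(=O)[O-].c1cc[nH+]cc1.c1cc[nH+]cc1 | intermediate
37 | target | C[C@@H]1CC=C2[C@@H](CCC[C@@]2(C)CC[C@@]2(C)C3=CCCC(C)(C)[C@H]3CC[C@@H]2C)[C@]1(C)Cc1cc(OS(=O)(=O)O)ccc1OS(=O)(=O)O | target

## Step count and least certain steps

Total step count: 20.
Longest linear sequence: 14 (steps 1–10 and 17–20). The ring C/D branch (steps 11–16) has 6 steps.

**Step 17 (key step).**
- What may go wrong: oxidative addition at the fully substituted C14 may be slower than elimination of the activated ester or attack at C17. The γ-carbon carries four carbon neighbours, and β attack puckers ring C toward a boat. Part of the valuable organometallic may also be lost by protonation or homocoupling.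
- Fallback: it sets out from 29 and 16 and comes back at 33. It moves the fragment union to the stereoelectronically matched C10.
- Right half: 29 is opened in the same anti-SN2′ sense with a small nucleophile used in excess (vinylmagnesium bromide, CuBr·SMe2) to give the C14-vinyl octalin F1. Selective hydroboration of the vinyl group (9-BBN, then NaOH/H2O2) gives the primary alcohol F2. Treatment with I2/PPh3/imidazole gives the iodide F3.
- Left half and union: alcohol 16 is esterified with 2-(diphenylphosphanyl)benzoic acid to the ortho-diphenylphosphanylbenzoate F4. The Grignard reagent from F3 (t-BuLi, MgBr2) with CuBr·SMe2 then substitutes F4 in a phosphine-directed syn-SN2′ reaction. This forms C10–C12 on the β face, axially on ring B, and gives 33. Steps 8–10 are then not needed.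

**Step 4.**
- What may go wrong: discrimination between the methyl and the benzyl face of the planar dienone may be poor, because the aryl group can turn away from the ring. The result would be a mixture of diastereomers, each of high ee. A second addition to the product enone is the other risk.
- Fallback: it sets out from Grignard reagent 10 (made from 9) and comes back at 13. It takes C2 from the chiral pool and sets C28 and C6 by substrate control.
- Alkylations: (R)-5-methylcyclohex-2-en-1-one F5 is benzylated at C28 (LDA, 2,5-dimethoxybenzyl bromide) to the 6-benzyl enone F6. Methylation (LDA, MeI) occurs anti to the neighbouring methyl and gives the 6-benzyl-5,6-dimethyl enone F7.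
- Carbonyl transposition: nucleophilic epoxidation (H2O2, NaOH) gives the epoxy ketone F8. Wharton transposition (N2H4, AcOH) gives the allylic alcohol F9. Oxidation (MnO2) gives 4-(2,5-dimethoxybenzyl)-4,5-dimethylcyclohex-2-en-1-one F10.
- Return to the route: copper-catalysed addition of 10 to F10 occurs anti to the axial benzyl group and trans to the C2 methyl, and gives 13.

**Step 6.**
- What may go wrong: material may be diverted into the bridged ketol (C9 onto C4), or the strained tetrasubstituted enone may form incompletely or deconjugate, because both aldol modes close six-membered rings.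
- Fallback: it sets out from 12 and comes back at 15. It fixes the nucleophilic carbon beforehand.
- Sequence: in 12 only C5 bears α-hydrogens, so LDA/TMSCl gives the 2-silyloxydiene F11 regiospecifically. TiCl4 triggers an intramolecular Mukaiyama aldol reaction of C5 with the ketal carbon C10 to give the bicyclic β-(2-hydroxyethoxy) ketone F12. DBU eliminates the alkoxy group to give the cross-conjugated dienone F13. Me2CuLi then adds to the less substituted C2 terminus, β and trans to C7, to give 15.

**Step 15.**
- What may go wrong: facial selectivity at C17 may be poor, because the geometry of the chromium-bound aldehyde in the closing transition state is not rigidly defined.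
- Fallback: it sets out from crude 28 containing its C17β epimer F14 and comes back at 28. It replaces substrate control in the C–C bond formation by hindered-hydride control.
- Sequence: the mixture is oxidised (Dess–Martin periodinane) to the ring C/D enone F15. L-Selectride attacks the enone from the equatorial β side to give the axial α alcohol 28.

## Further compounds

F1 | step 17 | 1-ethenyl-1,2,5,5-tetramethyl-1,2,3,4,4a,5,6,7-octahydronaphthalene (vinyl β) | C=C[C@@]1(C)C2=CCCC(C)(C)[C@H]2CC[C@@H]1C
F2 | step 17 | 2-(1,2,5,5-tetramethyl-1,2,3,4,4a,5,6,7-octahydronaphthalen-1-yl)ethan-1-ol | OCC[C@@]1(C)C2=CCCC(C)(C)[C@H]2CC[C@@H]1C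
F3 | step 17 | 1-(2-iodoethyl)-1,2,5,5-tetramethyl-1,2,3,4,4a,5,6,7-octahydronaphthalene | ICC[C@@]1(C)C2=CCCC(C)(C)[C@H]2CC[C@@H]1C
F4 | step 17 | 2-(diphenylphosphanyl)benzoate of 16 | C[C@@H]1C[C@H](OC(=O)c2ccccc2P(c2ccccc2)c2ccccc2)C2=C(C)CCC[C@H]2[C@]1(C)Cc1cc(OC)ccc1OC
F5 | step 4 | (R)-5-methylcyclohex-2-en-1-one | C[C@@H]1CC=CC(=O)C1
F6 | step 4 | 6-(2,5-dimethoxybenzyl)-5-methylcyclohex-2-en-1-one (trans) | C[C@@H]1CC=CC(=O)[C@H]1Cc1cc(OC)ccc1OC
F7 | step 4 | 6-(2,5-dimethoxybenzyl)-5,6-dimethylcyclohex-2-en-1-one (methyls trans) | C[C@@H]1CC=CC(=O)[C@]1(C)Cc1cc(OC)ccc1OC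
F8 | step 4 | 2,3-epoxide of F7 | C[C@@H]1CC2OC2C(=O)[C@]1(C)Cc1cc(OC)ccc1OC
F9 | step 4 | 4-(2,5-dimethoxybenzyl)-4,5-dimethylcyclohex-2-en-1-ol | C[C@@H]1CC(O)C=C[C@]1(C)Cc1cc(OC)ccc1OC
F10 | step 4 | 4-(2,5-dimethoxybenzyl)-4,5-dimethylcyclohex-2-en-1-one | C[C@@H]1CC(=O)C=C[C@]1(C)Cc1cc(OC)ccc1OC
F11 | step 6 | 2-silyloxydiene of 12 | C1=CC(O[Si](C)(C)C)=C[C@@H](CCCC2(C)OCCO2)[C@]1(C)Cc1cc(OC)ccc1OC
F12 | step 6 | bicyclic β-(2-hydroxyethoxy) enone | C1=CC(=O)C2[C@@H](CCCC2(C)OCCO)[C@]1(C)Cc1cc(OC)ccc1OC
F13 | step 6 | ring A/B cross-conjugated dienone | C1=CC(=O)C2=C(C)CCC[C@H]2[C@]1(C)Cc1cc(OC)ccc1OC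
F14 | step 15 | C17β epimer of 28 | CC1=C2[C@@H](O)CCC(C)(C)[C@H]2CC[C@@H]1C
F15 | step 15 | ring C/D enone (C17=O, C16=C14) | CC1=C2C(=O)CCC(C)(C)[C@H]2CC[C@@H]1C
A1 | alternative 1 | ring A/B neopentyl aldehyde (C12 = CHO) | C[C@@H]1CC=C2[C@@H](CCC[C@@]2(C)C=O)[C@]1(C)Cc1cc(OC)ccc1OC
A2 | alternative 1 | ring C/D 1-phenyltetrazol-5-yl sulfone (at C13) | O=S(=O)(C[C@@]1(C)C2=CCCC(C)(C)[C@H]2CC[C@@H]1C)c1nnnn1-c1ccccc1
A3 | alternative 1 | (E)-12,13-didehydro derivative of 33 | C[C@@H]1CC=C2[C@@H](CCC[C@@]2(C)/C=C/[C@@]2(C)C3=CCCC(C)(C)[C@H]3CC[C@@H]2C)[C@]1(C)Cc1cc(OC)ccc1OC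
A4 | alternative 2 | unrearranged trans,trans-bis(decalin) bis(exomethylene) compound | C=C1CC[C@@H]2[C@](C)(CCC[C@@]2(C)CC[C@@H]2C(=C)CC[C@@H]3C(C)(C)CCC[C@@]23C)[C@H]1Cc1cc(OC)ccc1OC
A5 | alternative 3 | mixed succinate (C4β–O and C17β–O esters) | C[C@@H]1C[C@H](OC(=O)CCC(=O)O[C@H]2CCC(C)(C)[C@H]3CC[C@H](C)C(C)=C23)C2=C(C)CCC[C@H]2[C@]1(C)Cc1cc(OC)ccc1OC
A6 | alternative 3 | 12,13-dicarboxylic acid of 33 | C[C@@H]1CC=C2[C@@H](CCC[C@@]2(C)C(C(=O)O)C(C(=O)O)[C@@]2(C)C3=CCCC(C)(C)[C@H]3CC[C@@H]2C)[C@]1(C)Cc1cc(OC)ccc1OC
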